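A flask cannot make more D than it was charged with J, so autumn and spring, each with 10.0 J per G, have a ceiling of that many turnovers per G.

| flask | J | G | temperature | remark | time |
|---|---|---|---|---|---|
| blue | 0.025 M | 5 mM | 35 °C | run made earlier |  |
| amber | 0.10 M | 5 mM | 50 °C | run made earlier |  |
| ochre | 0.050 M | 7.5 mM | 35 °C | run made earlier |  |
| autumn | 0.050 M | 5.0 mM | 40 °C |  | 12 min |
| spring | 0.050 M | 5.0 mM | 60 °C |  | 12 min |

| run | time / min | D / % | J / % | E / % |
|---|---|---|---|---|
| blue | 0.833 | 0 | 95 | 6 |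
| blue | 1.33 | 3 | 90 | 9 |
| blue | 2.00 | 2 | 88 | 9 |
| blue | 4.00 | 11 | 79 | 5 |
| blue | 6.00 | 17 | 72 | 7 |
| blue | 10.0 | 31 | 65 | 5 |
| amber | 0.500 | 5 | 95 | 3 |
| amber | 0.833 | 0 | 91 | 6 |
| amber | 1.33 | 8 | 83 | 3 |
| amber | 2.50 | 16 | 85 | 1 |
| amber | 4.00 | 25 | 68 | 0 |
| amber | 6.00 | 32 | 63 | 5 |
| ochre | 0.833 | 2 | 89 | 7 |
| ochre | 2.50 | 7 | 83 | 16 |
| ochre | 4.00 | 14 | 78 | 8 |
| ochre | 6.00 | 15 | 73 | 6 |
| ochre | 10.0 | 28 | 64 | 4 |

(scatter of a reading: 2 percentage points)

- which of these there is most of at the end, counted by the J in it, autumn (J / E / D)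
- which of these there is most of at the end, counted by the J in it, spring (J / E / D)
- final amount of the leader among these, as a percentage of the J charged, in autumn
- final amount of the leader among these, as a percentage of the J charged, in spring



The earlier runs look contradictory: ochre has 1.50 times the G of blue, yet at 10.0 min its D reads 28% against blue's 31%. I clear this with a scale whose zero is the first-order case. If the rate were first order in J and in G, the share converted would ignore the J charge, and ochre would read 46.5%. Ochre also has more J, so I count in turnover frequency, w: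

w = cD / (cG · t)

This gives 0.155 min⁻¹ in blue and 0.187 min⁻¹ in ochre. Their ratio, with the scatter of single readings, gives a reading of 0.268 for the order in J, far from first order, so the shares no longer clash.

Amber reads 1.07 min⁻¹. Against ochre that is a factor 5.71 over 15.0 K, which I spread evenly on a logarithmic scale. Amber also has more J than ochre, worth a factor 1.20 by that order; I leave it in, so my temperature factor stands on the high side.

Autumn has ochre's J, so I carry ochre's w to autumn's temperature on that scale, and the D made per G charged per minute there is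

w = 0.334 min⁻¹

So D is 40.0%. With E at ochre's last 4%, J stays ahead at 56.0%.

For spring, w = 3.41 min⁻¹, which asks for 40.9 turnovers in 12 min, more than the ceiling. I therefore commit to D leading, with no figure beyond that ceiling.

The forecast names J at 56% in autumn, close to my J, and D at 90% in spring, where “conversion should finish within minutes”.

The flask gives J at 55.2% in autumn and D at 78.7% in spring.

    G ⇌ X (K = 28.0, k = 0.0150 min⁻¹, Ea = 98.0 kJ mol⁻¹, ΔH = −44.0 kJ mol⁻¹)
    E ⇌ G + D (K = 0.180 M, k = 0.800 min⁻¹, Ea = 92.0 kJ mol⁻¹, ΔH = −58.0 kJ mol⁻¹)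
    J + G ⇌ E (K = 700 M⁻¹, k = 24.0 M⁻¹ min⁻¹, Ea = 64.0 kJ mol⁻¹, ΔH = 5.00 kJ mol⁻¹)
    J + G → Q (k = 1.10 M⁻¹ min⁻¹, Ea = 44.0 kJ mol⁻¹)
    (constants at 40 °C)

Autumn's D of 39.2% means w = 0.327 min⁻¹, against my 0.334 min⁻¹. Spring's D of 78.7% means w = 0.656 min⁻¹, less than my 3.41 min⁻¹. The neighbour flask is autumn with J lowered to 0.030 M. Held at my autumn w, it reckons D at 66.7%. That flask stands at 47.6% D, which means w = 0.238 min⁻¹, less than my 0.334 min⁻¹, with 45.7% of its J left.

The readings were computed from invented constants; scatter was added.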